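# Proposed total synthesis of CNP0273650.13 (28) through an intramolecular nitrile oxide cycloaddition

## Analysis of the target

Target 28 is a daucane-type diester built on a cyclopentane cis-fused to a cycloheptene (bicyclo[5.3.0]dec-8-ene). Working numbers used throughout: C1 is the quaternary, methyl-bearing ring-fusion carbon, C2 and C3 are the CH2 groups of the five-membered ring, C4 is the tertiary carbinol carrying the isopropyl group, C5 is the ring-fusion CH, C6 the aroyloxy CH, C7 a CH2, C8 the methyl-bearing alkene carbon, C9 the alkene CH and C10 the allylic tigloyloxy CH. There are five stereocentres, (1R,4R,5S,6R,10S): the C1 methyl group, H-5 and the isopropyl group lie on one face of the bicycle and the three oxygens O4, O6 and O10 on the other, so O4 is cis to C6 and to C10 on the cyclopentane and H-6 is cis to H-5. The sensitive groups are the free tertiary alcohol, two different esters on secondary carbinols (an allylic (E)-2-methylbut-2-enoate at C10, a 4-hydroxybenzoate with a free phenol at C6) and the C8=C9 alkene, which sits β,γ to C6 and would move into conjugation with a carbonyl there. The difficulty lies in the quaternary C1 flanked by two stereocentres, in the seven-membered ring, and in the C4–C5–C6 array, which at the ketone stage is a tertiary aldol open to retro-aldol cleavage, dehydration and epimerisation at C5; in addition O6 and O10 must receive different acyl groups. The strategy rests on the array O4–C4–C5–C6–O6: a tertiary oxygen on C4 cis to the C6 substituent of C5 is what a 2-isoxazoline fused across C4–C5, with its C=N carbon at C6, becomes after N–O cleavage. Because C5–C6 is also a bond of the seven-membered ring, forming that isoxazoline intramolecularly from a chain attached to C1 closes the carbocycle and sets C4 and C5 in one step.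

## Retrosynthetic reasoning

**28 to 27, and 27 to 25 + 26.** The phenol is unmasked last: the O-acetyl group of 27 can be removed by aminolysis without touching the two alkyl esters, and a free phenol would interfere with any acylation. The aroyl C–O bond at O6 is cut next, to diol 25 and acid chloride 26. This cut is clean only because the tigloyl group is already on O10 in 25: O6–H is then the single secondary hydroxyl, the tertiary O4–H does not acylate, and the two secondary oxygens never have to be told apart.

**25 to 23 to 21.** The C6–H bond is cut back to hydroxy ketone 23. The forward reduction has to add hydride to the face of C6 next to H-5, which a boron chelate between O4 and the ketone oxygen should direct. Ketone 23 is isoxazoline 21 after reductive N–O cleavage and hydrolysis of the imine. This step adds no skeletal bond; it releases the aldol that the N–O bridge had held in a non-enolisable form.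

**21 to 19 (by way of nitrile oxide 20).** The C5–C6 bond and the C4–O bond are cut together. C5–C6 is chosen because it is the only bond of the cycloheptene whose formation can be coupled to the delivery of oxygen to C4. Cutting it returns C4 and C5 to a plain trisubstituted cyclopentene alkene and leaves an open chain on C1, so that C4, C5 and, one step later, C6 all derive from the two stereocentres C1 and C10 of 19. Cuts at C6–C7 or C9–C10 would leave the C4/C5/C6 triad to be built separately. Forward, the dipole carbon of 20 must bond to C5 and its oxygen to C4, on the ring face that carries C10, through a seven-membered transition state.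

**19 to 18 to 16 + 17.** The oxime is traced to cyclic acetal 18, so that the β,γ-unsaturated aldehyde is never a free intermediate. The C7–C8 bond is then cut between (Z)-alkenyl iodide 16 and zinc reagent 17, which supplies C7 and C6 with C6 already at the aldehyde oxidation level. A cross-coupling with retention is preferred to an olefination for C8=C9 because the geometry is then decided at the iodide, where it can be set without ambiguity.

**16 to 14 + 15, and 14 to 12.** The tigloyl C–O bond at O10 is cut to alcohol 14 and acid chloride 15; acylating here uses the final ester as the protecting group of O10. Iodide 14 is traced to alkyne 12: a hydroxyl-directed trans-hydrometalation puts hydrogen on C9 and the metal, then iodine, on C8 on the side of C10, which is the substitution pattern of the Z-alkene. The alkyne is thus the precursor of the trisubstituted alkene and needs the free C10 hydroxyl as directing group.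

**12 to 11 to 10 to 8 to 6 + 7.** The C10–H bond is cut to ynone 11 so that the C10 configuration is set by a chiral reduction catalyst and not by the substrate. Ynone 11 comes by oxidation from carbinol 10, whose C1–C10 bond is cut by a [2,3]-sigmatropic transform to propargyl ether 8. In 8 the oxygen sits on C4 and the C5=C1 alkene accepts the carbon, so the shift relays the C4 configuration to the quaternary C1 and leaves the C4=C5 alkene needed later. An ester-enolate [3,3] shift of an α-alkoxy ester would make the same bond, but its C10 configuration would hinge on a chair/boat preference that is hard to call for a cyclopentenyl ester, and it would not provide the alkyne. Ether 8 is made from cyclopentenol 6 and bromide 7.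

**6 to 5 to 4 to 2 to 1.** Alcohol 6 is taken from the chiral pool: its carbinol carbon is C4 of 1 and its methyl-bearing alkene carbon is C1 of 1. Retrosynthetically a formyl group is added to C5 (enal 4, through silyl ether 5), and the enal is opened by an aldol transform and reconnected to the cyclohexene of silyl ether 2. Forward this is ozonolysis, aldol condensation and loss of the formyl carbon by decarbonylation. The C4 oxygen of 1 is therefore used twice: it is given up in the sigmatropic shift to write the configuration of C1, and an oxygen returns to the same face of C4 in the cycloaddition.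

## Alternatives that were turned down

**Alternative 1: ring contraction that keeps the C4 oxygen.**
- Disconnection: the seven-membered ring is removed entirely and the C4 carbinol is retained from the monoterpene.
- Forward key step: ozonolysis with amine-catalysed aldol condensation in the same flask, which forms the C5=C1 bond and gives enal A1 (the compound the chosen route also passes as 4).
- For: C4 arrives with its oxygen and correct configuration, and the formyl carbon is already bonded to C5 and can become C6. On oxygen and atom economy this plan is stronger, since the chosen route deletes the formyl carbon and the C4–O bond and later puts an oxygen back.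
- Against: everything difficult lies after A1.
  - The quaternary C1 must be made by adding a carbon nucleophile to the β-carbon of a tetrasubstituted enal next to a fully substituted carbon.
  - Facial control would come only from C4, whose silyloxy and isopropyl groups differ little in size.
  - H-5 must then be set cis to the C1 methyl group, and the seven-membered ring with two carbinol centres built by separate C–C bond formations.
- Comparison: the chosen strategy spends the C4–O bond to set C1 by a suprafacial shift and recovers O4 in the step that also sets C5 and closes the ring, so three stereocentres follow from geometry. The price is the decarbonylation and two protecting-group steps.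

**Alternative 2: aldol-lactonisation to a β-lactone.**
- Disconnection: the C4–C5 bond and the acyl C6–O4 bond.
- Forward key step: the activated acid of keto acid A2 forms an ammonium enolate at C5, which adds to the isopropyl ketone; the aldolate closes onto the acyl ammonium to give the cyclopentane-fused β-lactone A3.
- For: it creates the same cis O4/C6 relationship at C4/C5, under mild organocatalytic conditions that can be made catalyst-controlled. C6 arrives as a carboxyl derivative, more robust than hydroxy ketone 23; on functional-group stability this plan is stronger.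
- Against:
  - An isopropyl ketone is a hindered acceptor for a reaction that works best with unhindered ketones.
  - The face of C5 relative to the quaternary C1 is not tied by a tether and must be won by the catalyst against substrate bias.
  - A2 needs C1 and C10 set in an open chain.
  - After A3 the seven-membered ring is still missing: C6–C7 by acyl substitution on the lactone, C8=C9 by a later ring closure, then reduction at C6.
- Comparison: the chosen strategy closes both rings and sets C4 and C5 in one step; avoiding a sensitive hydroxy ketone would be bought with several more C–C bond-forming steps.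

**Alternative 3: bis-allyl (3+4) annulation of a dialdehyde.**
- Disconnection: C6–C7 and C9–C10.
- Forward key step: the cis-dialdehyde A4 reacts with the conjunctive reagent A5. A tin-mediated allylation of the C6 aldehyde by the allyl iodide end is followed by Lewis-acid-promoted addition of the allylsilane end to the C10 aldehyde, closing the ring to diol A6.
- For: it is the most convergent plan. One reagent supplies C7–C8–C9, closes the seven-membered ring and creates both secondary carbinols; in ring-forming economy it is stronger than the chosen route.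
- Against:
  - A4 is a β-silyloxy aldehyde at C5 with an acidic α-hydrogen, so epimerisation at C5 or β-elimination of the C4 oxygen threatens.
  - Both aldehydes are hindered, and the two new carbinol centres would arise under weak control.
  - The exocyclic methylene at C8 must be moved into the ring specifically to C8=C9 although C7=C8 is equally available.
  - O6 and O10 emerge as two similar secondary alcohols that need different esters.
- Comparison: the chosen route fixes the alkene position from an alkyne, sets C10 by a catalyst and has O10 acylated before O6 exists; it pays with linear length.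

Key step: step 13

Remark: 1 is taken as enantiomerically pure (S) material, so that C4 of 1 is the only source of absolute configuration up to step 8; 1, 7, 15, 17 and 26 are commercial.

## Route

Step 1
Reactants: 1 (S)-terpinen-4-ol
Product: 2 triethyl{[(1S)-4-methyl-1-(propan-2-yl)cyclohex-3-en-1-yl]oxy}silane
Conditions: Et3SiOTf, 2,6-lutidine, CH2Cl2, −78 °C → 0 °C
Reagents that add atoms: triethylsilyl trifluoromethanesulfonate, CC[Si](CC)(CC)OS(=O)(=O)C(F)(F)F
Why: Silylation of a hindered tertiary alcohol with a silyl triflate and a non-nucleophilic base is standard. The silyl ether is needed so that in step 2 only the newly formed aldol hydroxyl, not the C4 oxygen, is eliminated when the enal forms.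

Step 2
Reactants: 2 triethyl{[(1S)-4-methyl-1-(propan-2-yl)cyclohex-3-en-1-yl]oxy}silane
Product: 4 (5R)-2-methyl-5-(propan-2-yl)-5-[(triethylsilyl)oxy]cyclopent-1-ene-1-carbaldehyde, via keto aldehyde 3 (not isolated)
Conditions: O3, CH2Cl2, −78 °C; Me2S, −78 °C → rt; piperidine (0.3 equiv), AcOH (0.3 equiv), 40 °C
Reagents that add atoms: ozone, [O-][O+]=O
Why: Ozonolysis cleaves the only alkene to keto aldehyde 3. Under amine–acid catalysis the enamine carbon of the aldehyde (future C5) adds to the methyl ketone (future C1) in a five-membered intramolecular aldol closure, and the new tertiary aldol dehydrates to the tetrasubstituted enal (aldol condensation). The C4 stereocentre is not touched.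

Step 3
Reactants: 4 (5R)-2-methyl-5-(propan-2-yl)-5-[(triethylsilyl)oxy]cyclopent-1-ene-1-carbaldehyde
Product: 5 triethyl{[(1R)-3-methyl-1-(propan-2-yl)cyclopent-2-en-1-yl]oxy}silane
Conditions: RhCl(PPh3)3 (1.1 equiv), toluene, 110 °C
Reagents that add atoms: none
Why: Tsuji–Wilkinson decarbonylation: the formyl C–H bond adds to monovalent rhodium, CO migrates to the metal and the alkenyl hydride eliminates reductively, so hydrogen replaces the formyl group without moving the double bond. The complex is used stoichiometrically because the carbonyl complex formed does not turn over at this temperature.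

Step 4
Reactants: 5 triethyl{[(1R)-3-methyl-1-(propan-2-yl)cyclopent-2-en-1-yl]oxy}silane
Product: 6 (1R)-3-methyl-1-(propan-2-yl)cyclopent-2-en-1-ol
Conditions: Bu4NF, THF, rt
Reagents that add atoms: none
Why: Fluoride cleaves the Si–O bond of the tertiary allylic silyl ether under conditions too mild to ionise the allylic alcohol.

Step 5
Reactants: 6 (1R)-3-methyl-1-(propan-2-yl)cyclopent-2-en-1-ol; 7 1-bromobut-2-yne
Product: 8 (3R)-3-(but-2-yn-1-yloxy)-1-methyl-3-(propan-2-yl)cyclopent-1-ene
Conditions: KH, THF, 0 °C; 7, Bu4NI (0.1 equiv), 0 °C → rt
Reagents that add atoms: 1-bromobut-2-yne (7), CC#CCBr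
Why: Williamson etherification of the potassium alkoxide. The alkoxide is hindered, but the electrophile is a primary, unbranched propargylic bromide and iodide catalysis helps.

Step 6
Reactants: 8 (3R)-3-(but-2-yn-1-yloxy)-1-methyl-3-(propan-2-yl)cyclopent-1-ene
Product: 10 1-[(1R)-1-methyl-3-(propan-2-yl)cyclopent-2-en-1-yl]but-2-yn-1-ol (both epimers at the carbinol carbon C10), via lithiated ether 9 (not isolated)
Conditions: n-BuLi, THF, −78 °C → −40 °C; H2O
Reagents that add atoms: none
Why: [2,3]-Wittig rearrangement of the propargyl-stabilised α-oxy carbanion 9 through a five-membered envelope. The C10–C1 bond forms on the ring face from which the oxygen leaves (suprafacial), so the C4 configuration of 8 is relayed to the new quaternary C1 (R) while the double bond moves to C4=C5. C10 forms without reliable control, which is of no consequence because step 7 removes that centre.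

Step 7
Reactants: 10 1-[(1R)-1-methyl-3-(propan-2-yl)cyclopent-2-en-1-yl]but-2-yn-1-ol (both C10 epimers)
Product: 11 1-[(1R)-1-methyl-3-(propan-2-yl)cyclopent-2-en-1-yl]but-2-yn-1-one
Conditions: Dess–Martin periodinane, NaHCO3, CH2Cl2, 0 °C → rt
Reagents that add atoms: none
Why: Dess–Martin oxidation of a secondary propargylic alcohol under buffered, non-acidic conditions. The ketone has no α-hydrogen on the ring side, so C1 cannot epimerise.

Step 8
Reactants: 11 1-[(1R)-1-methyl-3-(propan-2-yl)cyclopent-2-en-1-yl]but-2-yn-1-one
Product: 12 (1R)-1-[(1R)-1-methyl-3-(propan-2-yl)cyclopent-2-en-1-yl]but-2-yn-1-ol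
Conditions: (R)-1-methyl-3,3-diphenyltetrahydro-1H,3H-pyrrolo[1,2-c][1,3,2]oxazaborole (0.5 equiv), catecholborane, CH2Cl2, −78 °C → −40 °C
Reagents that add atoms: none
Why: Corey–Bakshi–Shibata reduction: the ketone binds the ring boron of the oxazaborolidine with the tert-alkyl group (large) turned away and the slim propynyl group (small) towards the catalyst. Hydride from the nitrogen-bound borane is then expected to give the (R)-carbinol, which is the C10 configuration of the target, under reagent control. Catecholborane at this temperature should not hydroborate the alkene or the alkyne.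

Step 9
Reactants: 12 (1R)-1-[(1R)-1-methyl-3-(propan-2-yl)cyclopent-2-en-1-yl]but-2-yn-1-ol
Product: 14 (1S,2Z)-3-iodo-1-[(1R)-1-methyl-3-(propan-2-yl)cyclopent-2-en-1-yl]but-2-en-1-ol, via alkenylalanate 13 (not isolated)
Conditions: NaAlH2(OCH2CH2OMe)2, THF, 0 °C → rt; EtOAc; I2, −78 °C → 0 °C
Reagents that add atoms: iodine, II
Why: Hydroxyl-directed trans-hydroalumination of the propargylic alcohol: the alkoxyaluminium hydride delivers hydride to C9 and leaves aluminium on C8 in the five-membered alanate 13, which holds C10 and the metal cis. Iodinolysis with retention gives the (Z)-iodoalkene and so sets the C8=C9 geometry that the seven-membered ring needs.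

Step 10
Reactants: 14 (1S,2Z)-3-iodo-1-[(1R)-1-methyl-3-(propan-2-yl)cyclopent-2-en-1-yl]but-2-en-1-ol; 15 (2E)-2-methylbut-2-enoyl chloride
Product: 16 (1S,2Z)-3-iodo-1-[(1R)-1-methyl-3-(propan-2-yl)cyclopent-2-en-1-yl]but-2-en-1-yl (2E)-2-methylbut-2-enoate
Conditions: 15, pyridine, 4-(dimethylamino)pyridine (0.2 equiv), CH2Cl2, 0 °C → rt
Reagents that add atoms: (2E)-2-methylbut-2-enoyl chloride (15), C/C=C(\C)C(Cl)=O
Why: Acylation of the neopentyl-type secondary alcohol through the acylpyridinium salt. Pyridine is used instead of a trialkylamine so that the acid chloride is not deprotonated to a vinylketene, which would give the deconjugated ester.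

Step 11
Reactants: 16 (1S,2Z)-3-iodo-1-[(1R)-1-methyl-3-(propan-2-yl)cyclopent-2-en-1-yl]but-2-en-1-yl (2E)-2-methylbut-2-enoate; 17 (1,3-dioxolan-2-ylmethyl)zinc bromide
Product: 18 (1S,2Z)-4-(1,3-dioxolan-2-yl)-3-methyl-1-[(1R)-1-methyl-3-(propan-2-yl)cyclopent-2-en-1-yl]but-2-en-1-yl (2E)-2-methylbut-2-enoate
Conditions: 17 (0.5 M in THF), Pd(PPh3)4 (5 mol %), THF, 50 °C
Reagents that add atoms: (1,3-dioxolan-2-ylmethyl)zinc bromide (17), Br[Zn]CC1OCCO1
Why: Negishi coupling: oxidative addition of the alkenyl iodide to zerovalent palladium, transmetalation from zinc and reductive elimination all proceed with retention at the alkene, so C7 ends up cis to C10. Oxidative addition to the C–I bond should be far faster than ionisation of the hindered allylic ester, the organozinc tolerates the ester, and C6 arrives masked as an acetal.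

Step 12
Reactants: 18 (1S,2Z)-4-(1,3-dioxolan-2-yl)-3-methyl-1-[(1R)-1-methyl-3-(propan-2-yl)cyclopent-2-en-1-yl]but-2-en-1-yl (2E)-2-methylbut-2-enoate
Product: 19 (1S,2Z)-5-(hydroxyimino)-3-methyl-1-[(1R)-1-methyl-3-(propan-2-yl)cyclopent-2-en-1-yl]pent-2-en-1-yl (2E)-2-methylbut-2-enoate (E/Z mixture at C=N)
Conditions: NH2OH·HCl, EtOH–H2O (4:1), 50 °C
Reagents that add atoms: hydroxylamine hydrochloride, Cl.NO
Why: Acid-catalysed exchange of the dioxolane with hydroxylamine (oxime formation). The aldehyde is trapped as it is released, so the C8=C9 bond has no opportunity to move into conjugation; the geometry at C=N is irrelevant for the next step.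

Step 13
Reactants: 19 (1S,2Z)-5-(hydroxyimino)-3-methyl-1-[(1R)-1-methyl-3-(propan-2-yl)cyclopent-2-en-1-yl]pent-2-en-1-yl (2E)-2-methylbut-2-enoate
Product: 21 tricyclic 2-isoxazoline (1R,4R,5S,10S) with an O–N=C bridge from C4 (oxygen) to C6 (C=N) and the tiglate on O10, via nitrile oxide 20 (not isolated)
Conditions: aq. NaOCl, CH2Cl2, 0 °C → rt, slow addition of 19 (final 0.005 M)
Reagents that add atoms: none
Why: Hypochlorite chlorinates the aldoxime carbon and the hydroximoyl chloride loses HCl to give nitrile oxide 20, which adds to the C4=C5 bond in a concerted, suprafacial (3+2) cycloaddition; the closest known reaction type is the intramolecular nitrile oxide–alkene cycloaddition that gives ring-fused 2-isoxazolines. The cycloheptene closes through C6–C5 in the exo (fused) mode, the dipole carbon attacking the alkene carbon nearer the tether so that C4 stays outside the carbocycle, and the isoxazoline is the five-membered ring of the cycloaddition itself, completed by the O–C4 bond. C5 is controlled by the tether: the dipole hangs from quaternary C1 through C10 and a short Z-configured arm, can reach only the alkene face syn to C10, and so C6 bonds cis to C10 and H-5 ends up cis to the C1 methyl group (5S, cis ring fusion). C4 is controlled by suprafaciality: both new bonds form on the same face, so oxygen is delivered to C4 cis to C6 (4R). The step needs the regiochemistry carbon-to-C5 and oxygen-to-C4, this facial sense, and cycloaddition ahead of dimerisation of 20. Regiochemistry is secured twice, since the nitrile oxide oxygen prefers the more substituted alkene carbon and the reverse orientation would require a bridged eight-membered carbocycle. The Z geometry of C8=C9 from step 9 holds C7 on the C10 side and makes the seven-membered transition state reachable, while the tiglate alkene and C8=C9 are out of intramolecular reach. High dilution and slow generation of 20 are used against furoxan formation.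

Step 14
Reactants: 21 tricyclic 2-isoxazoline (1R,4R,5S,10S)
Product: 23 (3R,3aR,8S,8aR)-3-hydroxy-6,8a-dimethyl-4-oxo-3-(propan-2-yl)-1,2,3,3a,4,5,8,8a-octahydroazulen-8-yl (2E)-2-methylbut-2-enoate, via hydroxy imine 22 (not isolated)
Conditions: Mo(CO)6, MeCN–H2O (10:1), 80 °C
Reagents that add atoms: water, O
Why: Zerovalent molybdenum cleaves the N–O bond reductively, and the β-hydroxy imine 22 hydrolyses in the aqueous medium to the ketone (the known unmasking of an isoxazoline to an aldol). The near-neutral medium is meant to spare the C5 stereocentre, the β,γ-alkene and the tertiary aldol; 23 is reduced without storage.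

Step 15
Reactants: 23 (3R,3aR,8S,8aR)-3-hydroxy-6,8a-dimethyl-4-oxo-3-(propan-2-yl)-1,2,3,3a,4,5,8,8a-octahydroazulen-8-yl (2E)-2-methylbut-2-enoate
Product: 25 (3R,3aS,4R,8S,8aR)-3,4-dihydroxy-6,8a-dimethyl-3-(propan-2-yl)-1,2,3,3a,4,5,8,8a-octahydroazulen-8-yl (2E)-2-methylbut-2-enoate, via diethylboron chelate 24 (not isolated)
Conditions: Et2BOMe, THF–MeOH (4:1), −78 °C; NaBH4, −78 °C; AcOH; MeOH evaporation
Reagents that add atoms: none
Why: Narasaka–Prasad reduction: the diethylboron unit bridges O4 and the ketone oxygen (24), which holds C4 in the carbonyl plane and leaves the two faces of C6 flanked by H-5 and by quaternary C1. External hydride should enter past H-5, the convex face of the cis-fused bicycle, so that H-6 is cis to H-5 and O6 cis to O4 (6R in working numbers). The ester is not reduced at −78 °C.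

Step 16
Reactants: 25 (3R,3aS,4R,8S,8aR)-3,4-dihydroxy-6,8a-dimethyl-3-(propan-2-yl)-1,2,3,3a,4,5,8,8a-octahydroazulen-8-yl (2E)-2-methylbut-2-enoate; 26 4-(acetyloxy)benzoyl chloride
Product: 27 (3R,3aS,4R,8S,8aR)-3-hydroxy-6,8a-dimethyl-8-{[(2E)-2-methylbut-2-enoyl]oxy}-3-(propan-2-yl)-1,2,3,3a,4,5,8,8a-octahydroazulen-4-yl 4-(acetyloxy)benzoate
Conditions: 26, pyridine, 4-(dimethylamino)pyridine (0.3 equiv), CH2Cl2, rt
Reagents that add atoms: 4-(acetyloxy)benzoyl chloride (26), CC(=O)Oc1ccc(cc1)C(Cl)=O
Why: Acylation through the acylpyridinium salt; O6–H is the only secondary hydroxyl and the tertiary O4–H does not react under these conditions.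

Step 17
Reactants: 27 (3R,3aS,4R,8S,8aR)-3-hydroxy-6,8a-dimethyl-8-{[(2E)-2-methylbut-2-enoyl]oxy}-3-(propan-2-yl)-1,2,3,3a,4,5,8,8a-octahydroazulen-4-yl 4-(acetyloxy)benzoate
Product: 28 (3R,3aS,4R,8S,8aR)-3-hydroxy-6,8a-dimethyl-8-{[(2E)-2-methylbut-2-enoyl]oxy}-3-(propan-2-yl)-1,2,3,3a,4,5,8,8a-octahydroazulen-4-yl 4-hydroxybenzoate
Conditions: pyrrolidine, CH2Cl2, 0 °C
Reagents that add atoms: none
Why: Aminolysis of the aryl acetate, whose phenoxide leaving group makes it far more reactive towards a secondary amine than the two alkyl esters. The tiglate, a poor conjugate acceptor, and the benzoate should stay intact.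

## Compound list

1 | (S)-terpinen-4-ol, (1S)-4-methyl-1-(propan-2-yl)cyclohex-3-en-1-ol | CC1=CC[C@](O)(C(C)C)CC1 | starting material
2 | triethyl{[(1S)-4-methyl-1-(propan-2-yl)cyclohex-3-en-1-yl]oxy}silane | CC1=CC[C@](O[Si](CC)(CC)CC)(C(C)C)CC1 | intermediate
3 | (3S)-6-oxo-3-(propan-2-yl)-3-[(triethylsilyl)oxy]heptanal | O=CC[C@](O[Si](CC)(CC)CC)(C(C)C)CCC(C)=O | intermediate
4 | (5R)-2-methyl-5-(propan-2-yl)-5-[(triethylsilyl)oxy]cyclopent-1-ene-1-carbaldehyde | O=CC1=C(C)CC[C@@]1(O[Si](CC)(CC)CC)C(C)C | intermediate
5 | triethyl{[(1R)-3-methyl-1-(propan-2-yl)cyclopent-2-en-1-yl]oxy}silane | CC1=C[C@](O[Si](CC)(CC)CC)(C(C)C)CC1 | intermediate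
6 | (1R)-3-methyl-1-(propan-2-yl)cyclopent-2-en-1-ol | CC1=C[C@](O)(C(C)C)CC1 | intermediate
7 | 1-bromobut-2-yne | CC#CCBr | starting material
8 | (3R)-3-(but-2-yn-1-yloxy)-1-methyl-3-(propan-2-yl)cyclopent-1-ene | CC1=C[C@](OCC#CC)(C(C)C)CC1 | intermediate
9 | α-lithio derivative of 8 (lithium on the O–CH carbon) | CC1=C[C@](OC([Li])C#CC)(C(C)C)CC1 | intermediate
10 | 1-[(1R)-1-methyl-3-(propan-2-yl)cyclopent-2-en-1-yl]but-2-yn-1-ol, both C10 epimers | CC#CC(O)[C@]1(C)CCC(C(C)C)=C1 | intermediate
11 | 1-[(1R)-1-methyl-3-(propan-2-yl)cyclopent-2-en-1-yl]but-2-yn-1-one | CC#CC(=O)[C@]1(C)CCC(C(C)C)=C1 | intermediate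
12 | (1R)-1-[(1R)-1-methyl-3-(propan-2-yl)cyclopent-2-en-1-yl]but-2-yn-1-ol | CC#C[C@H](O)[C@]1(C)CCC(C(C)C)=C1 | intermediate
13 | sodium alkenylalanate of 12: five-membered O10–Al–C8 ring, two 2-methoxyethoxy groups on aluminium | CC1=C[C@@H]([C@]2(C)CCC(C(C)C)=C2)O[Al-]1(OCCOC)OCCOC.[Na+] | intermediate
14 | (1S,2Z)-3-iodo-1-[(1R)-1-methyl-3-(propan-2-yl)cyclopent-2-en-1-yl]but-2-en-1-ol | I/C(C)=C\[C@H](O)[C@]1(C)CCC(C(C)C)=C1 | intermediate
15 | (2E)-2-methylbut-2-enoyl chloride (tigloyl chloride) | C/C=C(\C)C(Cl)=O | starting material
16 | (1S,2Z)-3-iodo-1-[(1R)-1-methyl-3-(propan-2-yl)cyclopent-2-en-1-yl]but-2-en-1-yl (2E)-2-methylbut-2-enoate | C/C=C(\C)C(=O)O[C@@H](/C=C(\I)C)[C@]1(C)CCC(C(C)C)=C1 | intermediate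
17 | (1,3-dioxolan-2-ylmethyl)zinc bromide | Br[Zn]CC1OCCO1 | starting material
18 | (1S,2Z)-4-(1,3-dioxolan-2-yl)-3-methyl-1-[(1R)-1-methyl-3-(propan-2-yl)cyclopent-2-en-1-yl]but-2-en-1-yl (2E)-2-methylbut-2-enoate | C/C=C(\C)C(=O)O[C@@H](/C=C(C)\CC1OCCO1)[C@]2(C)CCC(C(C)C)=C2 | intermediate
19 | (1S,2Z)-5-(hydroxyimino)-3-methyl-1-[(1R)-1-methyl-3-(propan-2-yl)cyclopent-2-en-1-yl]pent-2-en-1-yl (2E)-2-methylbut-2-enoate | C/C=C(\C)C(=O)O[C@@H](/C=C(C)\CC=NO)[C@]1(C)CCC(C(C)C)=C1 | intermediate
20 | nitrile oxide from 19 (C6≡N–O) | C/C=C(\C)C(=O)O[C@@H](/C=C(C)\CC#[N+][O-])[C@]1(C)CCC(C(C)C)=C1 | intermediate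
21 | tricyclic 2-isoxazoline, (1R,4R,5S,10S) in working numbers: O–N=C bridge from C4 to C6 on the cis-fused bicyclo[5.3.0]dec-8-ene, tiglate on O10 | C/C=C(\C)C(=O)O[C@H]1C=C(C)CC(=NO3)[C@@H]2[C@@]1(C)CC[C@@]23C(C)C | intermediate
22 | (3R,3aS,8S,8aR)-3-hydroxy-4-imino-6,8a-dimethyl-3-(propan-2-yl)-1,2,3,3a,4,5,8,8a-octahydroazulen-8-yl (2E)-2-methylbut-2-enoate | C/C=C(\C)C(=O)O[C@H]1C=C(C)CC(=N)[C@@H]2[C@@]1(C)CC[C@@]2(O)C(C)C | intermediate
23 | (3R,3aR,8S,8aR)-3-hydroxy-6,8a-dimethyl-4-oxo-3-(propan-2-yl)-1,2,3,3a,4,5,8,8a-octahydroazulen-8-yl (2E)-2-methylbut-2-enoate | C/C=C(\C)C(=O)O[C@H]1C=C(C)CC(=O)[C@@H]2[C@@]1(C)CC[C@@]2(O)C(C)C | intermediate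
24 | O4-diethylborinate of 23 (boron chelated to the C6 carbonyl oxygen) | C/C=C(\C)C(=O)O[C@H]1C=C(C)CC(=O)[C@@H]2[C@@]1(C)CC[C@@]2(OB(CC)CC)C(C)C | intermediate
25 | (3R,3aS,4R,8S,8aR)-3,4-dihydroxy-6,8a-dimethyl-3-(propan-2-yl)-1,2,3,3a,4,5,8,8a-octahydroazulen-8-yl (2E)-2-methylbut-2-enoate | C/C=C(\C)C(=O)O[C@H]1C=C(C)C[C@@H](O)[C@@H]2[C@@]1(C)CC[C@@]2(O)C(C)C | intermediate
26 | 4-(acetyloxy)benzoyl chloride | CC(=O)Oc1ccc(cc1)C(Cl)=O | starting material
27 | (3R,3aS,4R,8S,8aR)-3-hydroxy-6,8a-dimethyl-8-{[(2E)-2-methylbut-2-enoyl]oxy}-3-(propan-2-yl)-1,2,3,3a,4,5,8,8a-octahydroazulen-4-yl 4-(acetyloxy)benzoate | C/C=C(\C)C(=O)O[C@H]1C=C(C)C[C@@H](OC(=O)c2ccc(OC(C)=O)cc2)[C@@H]3[C@@]1(C)CC[C@@]3(O)C(C)C | intermediate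
28 | (3R,3aS,4R,8S,8aR)-3-hydroxy-6,8a-dimethyl-8-{[(2E)-2-methylbut-2-enoyl]oxy}-3-(propan-2-yl)-1,2,3,3a,4,5,8,8a-octahydroazulen-4-yl 4-hydroxybenzoate | C/C=C(\C)C(=O)O[C@H]1C=C(C)C[C@@H](OC(=O)c2ccc(O)cc2)[C@@H]2[C@@]1(C)CC[C@@]2(O)C(C)C | target

## Step count and least certain steps

Total: 17 steps. Longest linear sequence: 17 steps, from 1 to 28 (7, 15, 17 and 26 are purchased).

**Step 13 (key step).** The most likely failure is dimerisation of nitrile oxide 20 to a furoxan, or its interception by hypochlorite-derived species, outrunning a seven-membered ring closure onto a trisubstituted alkene whose oxygen-accepting carbon carries an isopropyl group. Fallback: from 19, heating in toluene (sealed vessel, about 150 °C) should bring about the thermal intramolecular oxime–olefin cycloaddition through the N–H nitrone tautomer, a dipole that cannot dimerise. This would give the N-unsubstituted isoxazolidine F1 with the same C5–C6 and C4–O bonds and the same tether-imposed configuration. N-Chlorination with N-chlorosuccinimide to the N-chloroisoxazolidine F2 and dehydrochlorination with 1,8-diazabicyclo[5.4.0]undec-7-ene would then rejoin the route at 21.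

**Step 6.** The most likely failure is loss of the sigmatropic pathway: the hindered propargylic anion on a tertiary ether may instead undergo a 1,2-shift by C–O homolysis, or deprotonation may occur at the propargylic methyl group with isomerisation to an allenyl ether. Fallback: from 6, O-alkylation with tributyl(iodomethyl)stannane (KH, THF) gives the stannylmethyl ether F3. Tin–lithium exchange with n-BuLi at −78 °C triggers the Still–Wittig [2,3] shift of an unstabilised carbanion, which sets C1 in the same suprafacial way and gives the primary alcohol F4. Oxidation gives the non-enolisable aldehyde F5, and addition of 1-propynylmagnesium bromide returns to the route at 10.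

**Step 3.** The most likely failure is slow oxidative addition of the rhodium complex into a formyl C–H bond flanked by two fully substituted carbons, so that at the temperature required the allylic silyl ether ionises or the alkene migrates. Fallback: from 4, Baeyer–Villiger oxidation with 3-chloroperoxybenzoic acid (NaHCO3 buffer) gives the enol formate F6 by alkenyl migration, and methanolysis (K2CO3, MeOH) gives ketone F7. This ketone can enolise only towards the methyl-bearing carbon, so KN(SiMe3)2 and N-phenylbis(trifluoromethanesulfonimide) give the single enol triflate F8. Reduction with Pd(OAc)2, PPh3, HCO2H and Bu3N in DMF replaces the triflate by hydrogen and rejoins the route at 5.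

**Step 14.** The most likely failure is enolisation of the liberated hydroxy ketone at 80 °C: migration of C8=C9 into conjugation with C6=O, epimerisation at C5, or retro-aldol cleavage or dehydration at C4. Fallback: from 21, the N–O bond is cleaved by one-electron reduction with SmI2 in THF at 0 °C and the imine is hydrolysed with aqueous B(OH)3 at room temperature. The hydroxy ketone is not isolated but taken in the same flask into the chelation-controlled reduction of step 15, so the route is rejoined at 25. This changes the reductant class (divalent samarium, no heating) and the tactic (the sensitive ketone is never handled). It makes no new compound.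

**Step 15.** The most likely failure is poor facial selectivity, because the hindered tertiary hydroxyl at C4 may not form the boron chelate and hydride would then attack an unchelated ketone. Fallback: from 23, if hydride attack favours the other face, the 6-epimeric diol F9 is used instead. Mitsunobu esterification with 4-(acetyloxy)benzoic acid (PPh3, diisopropyl azodicarboxylate) would install the aroyl group with inversion at C6 and rejoin the route at 27, bypassing step 16.

## Further compounds

F1 | step 13 | N-unsubstituted isoxazolidine: as 21 but with C6H–NH–O–C4 in place of C6=N–O–C4 | C/C=C(\C)C(=O)O[C@H]1C=C(C)CC(NO3)[C@@H]2[C@@]1(C)CC[C@@]23C(C)C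
F2 | step 13 | N-chloro derivative of F1 | C/C=C(\C)C(=O)O[C@H]1C=C(C)CC(N(Cl)O3)[C@@H]2[C@@]1(C)CC[C@@]23C(C)C
F3 | step 6 | tributyl({[(1R)-3-methyl-1-(propan-2-yl)cyclopent-2-en-1-yl]oxy}methyl)stannane | CC1=C[C@](OC[Sn](CCCC)(CCCC)CCCC)(C(C)C)CC1
F4 | step 6 | [(1R)-1-methyl-3-(propan-2-yl)cyclopent-2-en-1-yl]methanol | OC[C@]1(C)CCC(C(C)C)=C1
F5 | step 6 | (1R)-1-methyl-3-(propan-2-yl)cyclopent-2-ene-1-carbaldehyde | O=C[C@]1(C)CCC(C(C)C)=C1
F6 | step 3 | (5R)-2-methyl-5-(propan-2-yl)-5-[(triethylsilyl)oxy]cyclopent-1-en-1-yl formate | O=COC1=C(C)CC[C@@]1(O[Si](CC)(CC)CC)C(C)C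
F7 | step 3 | (2R)-5-methyl-2-(propan-2-yl)-2-[(triethylsilyl)oxy]cyclopentan-1-one, both C5 epimers | O=C1C(C)CC[C@@]1(O[Si](CC)(CC)CC)C(C)C
F8 | step 3 | (5R)-2-methyl-5-(propan-2-yl)-5-[(triethylsilyl)oxy]cyclopent-1-en-1-yl trifluoromethanesulfonate | CC1=C(OS(=O)(=O)C(F)(F)F)[C@](O[Si](CC)(CC)CC)(C(C)C)CC1
F0 | step 14 | none | none
F9 | step 15 | (3R,3aS,4S,8S,8aR)-3,4-dihydroxy-6,8a-dimethyl-3-(propan-2-yl)-1,2,3,3a,4,5,8,8a-octahydroazulen-8-yl (2E)-2-methylbut-2-enoate (6-epimer of 25) | C/C=C(\C)C(=O)O[C@H]1C=C(C)C[C@H](O)[C@@H]2[C@@]1(C)CC[C@@]2(O)C(C)C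
A1 | alternative 1 | (5R)-2-methyl-5-(propan-2-yl)-5-[(triethylsilyl)oxy]cyclopent-1-ene-1-carbaldehyde | O=CC1=C(C)CC[C@@]1(O[Si](CC)(CC)CC)C(C)C
A2 | alternative 2 | 3-(2,2-dimethyl-1,3-dioxolan-4-yl)-3,7-dimethyl-6-oxooctanoic acid, configured at C1 and C10 as in the target | OC(=O)C[C@@](C)(CCC(=O)C(C)C)[C@@H]1COC(C)(C)O1
A3 | alternative 2 | 2-(2,2-dimethyl-1,3-dioxolan-4-yl)-2-methyl-5-(propan-2-yl)-6-oxabicyclo[3.2.0]heptan-7-one | O=C1O[C@@]2(C(C)C)CC[C@@](C)([C@@H]3COC(C)(C)O3)[C@@H]12
A4 | alternative 3 | 1-methyl-3-(propan-2-yl)-3-[(triethylsilyl)oxy]cyclopentane-1,2-dicarbaldehyde (cis-dialdehyde) | O=C[C@@H]1[C@](C)(C=O)CC[C@@]1(O[Si](CC)(CC)CC)C(C)C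
A5 | alternative 3 | 3-iodo-2-[(trimethylsilyl)methyl]prop-1-ene | C=C(CI)C[Si](C)(C)C
A6 | alternative 3 | 8a-methyl-6-methylidene-3-(propan-2-yl)-3-[(triethylsilyl)oxy]decahydroazulene-4,8-diol | O[C@H]1CC(=C)C[C@@H](O)[C@@H]2[C@@]1(C)CC[C@@]2(O[Si](CC)(CC)CC)C(C)C
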